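The target is assembled by converting the ent-labdane decalin of andrographolide into the neo-clerodane decalin through a cationic backbone rearrangement, followed by oxidation-level adjustments and a furan Friedel–Crafts closure of ring C. In one operation the key step forms the C9–C20 and C5–C19 bonds, sets C9, C10 and C5, and creates the C3=C4 alkene of ring A. It exploits the array quaternary C5 (carrying C19), ring-fusion C10–H and quaternary C9 (carrying C20) shared by rings A and B. Its precursor is a 13,14,15,16-tetranor ent-labdane 8β,9β-epoxide with an axial C19 silyl ether on C4 and a 2-acetoxyethyl group (C11–C12) on C9.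

Key step: step 9

Remarks on the chemistry:
- Numbering: labdane numbering is used up to compound 9 and clerodane numbering from compound 10 on; the labels C11, C12 and C17–C20 stay with their atoms.
- Substrate design at C12: C12 is held at the alcohol level as an acetate. A C12 carboxyl derivative would destabilise the C9 cation, could close a γ-lactone onto the C8 oxygen (a ring the step must not form) and would make the epoxide base-labile.
- Substrate design at C19: C19 carries a bulky silyl ether, whose oxygen is a poor nucleophile toward the C10 cation and which is removed without hydrogenolysis.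
- Ring C is closed while C12 is still a silyl-protected carbinol, because a 3-acylfuran is deactivated at its C2; the ketone is made last.
- Assumption: the two C12 epimers formed in step 20 are carried together, because C12 ends as a ketone.

Step 1
Reactants: 1 andrographolide
Product: 2 19-O-(tert-butyldiphenylsilyl)andrographolide
Conditions: TBDPSCl (1.1 equiv), imidazole, DMF, 0 °C → rt
Reagents that add atoms: tert-butyl(chloro)diphenylsilane, CC(C)(C)[Si](Cl)(c1ccccc1)c1ccccc1
Why: Silyl ether formation should occur only at the primary C19 hydroxyl, which is far more accessible than the hindered secondary C3 and C14 hydroxyls, and it touches no stereocentre.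

Step 2
Reactants: 2 19-O-(tert-butyldiphenylsilyl)andrographolide
Product: 3 3α-hydroxy-19-(tert-butyldiphenylsilyloxy)-13,14,15,16-tetranor-ent-labd-8(17)-en-12-al
Conditions: KMnO4, MgSO4, acetone/H2O, −10 °C
Reagents that add atoms: potassium permanganate, [K+].[O-][Mn](=O)(=O)=O
Why: Permanganate oxidative cleavage should take the electron-poor conjugated C12=C13 alkene in preference to the hindered, unactivated exocyclic C8=C17 alkene, as in the classical side-chain degradation of labd-8(17)-enes, and the buffered cold conditions are meant to stop at the aldehyde.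

Step 3
Reactants: 3 3α-hydroxy-19-(tert-butyldiphenylsilyloxy)-13,14,15,16-tetranor-ent-labd-8(17)-en-12-al
Product: 4 19-(tert-butyldiphenylsilyloxy)-13,14,15,16-tetranor-ent-labd-8(17)-ene-3α,12-diol
Conditions: NaBH4, MeOH, 0 °C
Reagents that add atoms: none
Why: Borohydride reduction of the aldehyde gives the primary alcohol without affecting the silyl ether or the alkene.

Step 4
Reactants: 4 19-(tert-butyldiphenylsilyloxy)-13,14,15,16-tetranor-ent-labd-8(17)-ene-3α,12-diol
Product: 5 12-acetoxy-19-(tert-butyldiphenylsilyloxy)-13,14,15,16-tetranor-ent-labd-8(17)-en-3α-ol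
Conditions: Ac2O (1.1 equiv), pyridine, CH2Cl2, 0 °C
Reagents that add atoms: acetic anhydride, CC(=O)OC(C)=O
Why: Acylation should be selective for the unhindered primary C12 hydroxyl over the secondary C3 hydroxyl, which is flanked by quaternary C4.

Step 5
Reactants: 5 12-acetoxy-19-(tert-butyldiphenylsilyloxy)-13,14,15,16-tetranor-ent-labd-8(17)-en-3α-ol
Product: 6 O-3 imidazol-1-ylcarbonothioate of 5
Conditions: 1,1'-thiocarbonyldiimidazole, DMAP (cat.), ClCH2CH2Cl, 70 °C
Reagents that add atoms: 1,1'-thiocarbonyldiimidazole, S=C(n1ccnc1)n1ccnc1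
Why: Thiocarbonylation of the remaining C3 hydroxyl under neutral conditions provides the radical precursor for a Barton–McCombie deoxygenation.

Step 6
Reactants: 6 O-3 imidazol-1-ylcarbonothioate of 5
Product: 7 12-acetoxy-19-(tert-butyldiphenylsilyloxy)-13,14,15,16-tetranor-ent-labd-8(17)-ene
Conditions: Bu3SnH, AIBN (cat.), toluene, 100 °C
Reagents that add atoms: none
Why: Barton–McCombie radical deoxygenation replaces the C3 oxygen by hydrogen, so that C3 is no longer a stereocentre, and the isolated 1,1-disubstituted alkene is inert to the tin radical chain.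

Step 7
Reactants: 7 12-acetoxy-19-(tert-butyldiphenylsilyloxy)-13,14,15,16-tetranor-ent-labd-8(17)-ene
Product: 8 12-acetoxy-19-(tert-butyldiphenylsilyloxy)-13,14,15,16-tetranor-ent-labd-8(9)-ene
Conditions: TsOH·H2O (cat.), benzene, 80 °C
Reagents that add atoms: none
Why: Acid-catalysed alkene isomerisation through the tertiary C8 cation should lead to the thermodynamically preferred tetrasubstituted C8=C9 alkene (removing the C9 stereocentre), and neither the acetate, which could only close a seven-membered ring onto C8, nor the silyl ether should interfere.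

Step 8
Reactants: 8 12-acetoxy-19-(tert-butyldiphenylsilyloxy)-13,14,15,16-tetranor-ent-labd-8(9)-ene
Product: 9 12-acetoxy-19-(tert-butyldiphenylsilyloxy)-8β,9β-epoxy-13,14,15,16-tetranor-ent-labdane
Conditions: mCPBA, NaHCO3, CH2Cl2, 0 °C
Reagents that add atoms: 3-chloroperbenzoic acid, OOC(=O)c1cccc(Cl)c1
Why: Prilezhaev epoxidation of the tetrasubstituted alkene should occur on the β face, opposite the axial C10 methyl and the axial C19 substituent, which sets C8 and C9.

Step 9
Reactants: 9 12-acetoxy-19-(tert-butyldiphenylsilyloxy)-8β,9β-epoxy-13,14,15,16-tetranor-ent-labdane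
Product: 10 12-acetoxy-19-(tert-butyldiphenylsilyloxy)-13,14,15,16-tetranor-neo-clerod-3-en-8β-ol (5α-CH2OSi, 8α-CH3, 9α-CH3, 10β-H)
Conditions: BF3·OEt2 (3 equiv), CH2Cl2, −78 → −40 °C; then aq. NaHCO3
Reagents that add atoms: none
Why: Proposed new method: BF3 coordinates the epoxide oxygen and the C9–O bond ionises with simultaneous migration of the antiperiplanar axial C20 methyl from C10 to the α face of C9, after which axial H5 moves to the β face of C10 and the axial C19 carbon moves from C4 to the α face of C5, the C4 cation finally losing H3 to give the C3=C4 alkene. The closest known reaction type is the Lewis-acid backbone (friedo) rearrangement of terpenoid and steroid epoxides, which is established for one or two such shifts, together with its enzymatic counterpart in clerodane biosynthesis. No ring is closed. Each new stereocentre arises by a suprafacial 1,2-shift anti to the departing bond, so C9 (methyl α) is set by the β C9–O bond, C10 (H β) by the β-axial H5 and C5 (C19 α) by the α-axial C19 of the trans-decalin. The step needs opening at C9 rather than at C8 and completion of all three shifts before proton loss; what should favour this course is the trans-diaxial alignment of C20, H5 and C19, a C12 oxygen held two carbons away from C9 as a BF3-complexed acetate that can neither lactonise nor withdraw strongly, a bulky and poorly nucleophilic silyl ether on C19, and a cold, base-free medium.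

Step 10
Reactants: 10 12-acetoxy-19-(tert-butyldiphenylsilyloxy)-13,14,15,16-tetranor-neo-clerod-3-en-8β-ol
Product: 11 12-acetoxy-13,14,15,16-tetranor-neo-clerod-3-ene-8β,19-diol
Conditions: TBAF, AcOH, THF, rt → 45 °C
Reagents that add atoms: none
Why: Fluoride-mediated desilylation buffered with acetic acid frees the C19 hydroxyl while the C12 acetate and the tertiary alcohol stay intact.

Step 11
Reactants: 11 12-acetoxy-13,14,15,16-tetranor-neo-clerod-3-ene-8β,19-diol
Product: 12 12-acetoxy-13,14,15,16-tetranor-neo-clerod-3-ene-8β,18,19-triol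
Conditions: SeO2 (0.5 equiv), t-BuOOH, CH2Cl2, rt
Reagents that add atoms: selenium dioxide, O=[Se]=O; tert-butyl hydroperoxide, CC(C)(C)OO
Why: Riley allylic oxidation (ene reaction, then [2,3]-sigmatropic shift) should functionalise the C18 methyl, the only allylic C–H position on the more substituted alkene carbon C4 because C5 is quaternary.

Step 12
Reactants: 12 12-acetoxy-13,14,15,16-tetranor-neo-clerod-3-ene-8β,18,19-triol
Product: 13 12-acetoxy-8β-hydroxy-13,14,15,16-tetranor-neo-clerod-3-en-18,19-olide (carbonyl C18, ring oxygen on C19)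
Conditions: MnO2 (excess), CH2Cl2, rt
Reagents that add atoms: none
Why: MnO2 oxidises only the allylic C18 alcohol, and the resulting aldehyde is trapped by the C19 hydroxyl as a lactol that is oxidised further (oxidative lactonisation), so the carbonyl ends at C18.

Step 13
Reactants: 13 12-acetoxy-8β-hydroxy-13,14,15,16-tetranor-neo-clerod-3-en-18,19-olide
Product: 15 12-acetoxy-8β-hydroxy-13,14,15,16-tetranor-neo-cleroda-1,3-dien-18,19-olide, via 2-bromo lactone 14 (not isolated)
Conditions: NBS, AIBN (cat.), PhCF3, 80 °C; then DBU, rt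
Reagents that add atoms: none
Why: Wohl–Ziegler bromination should take the only allylic C–H position (C2, γ to the lactone carbonyl), and base-induced dehydrobromination then gives the conjugated C1=C2–C3=C4 dienyl lactone.

Step 14
Reactants: 15 12-acetoxy-8β-hydroxy-13,14,15,16-tetranor-neo-cleroda-1,3-dien-18,19-olide
Product: 16 12-acetoxy-13,14,15,16-tetranor-neo-cleroda-1,3,7-trien-18,19-olide
Conditions: POCl3, pyridine, 0 °C → rt
Reagents that add atoms: none
Why: Anti elimination (E2) of the dichlorophosphate of the axial 8β-hydroxyl can only use the trans-diaxial H7α within the ring, since C9 is quaternary, so the C7=C8 alkene should be the main product.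

Step 15
Reactants: 16 12-acetoxy-13,14,15,16-tetranor-neo-cleroda-1,3,7-trien-18,19-olide
Product: 17 12-acetoxy-7β,8β-epoxy-13,14,15,16-tetranor-neo-cleroda-1,3-dien-18,19-olide
Conditions: mCPBA, NaHCO3, CH2Cl2, 0 °C
Reagents that add atoms: 3-chloroperbenzoic acid, OOC(=O)c1cccc(Cl)c1
Why: Prilezhaev epoxidation should select the electron-rich trisubstituted C7=C8 alkene over the electron-poor dienyl lactone and attack its β face, because the α face is screened by the axial C20 methyl and the axial C19 methylene, which places the C7 oxygen β.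

Step 16
Reactants: 17 12-acetoxy-7β,8β-epoxy-13,14,15,16-tetranor-neo-cleroda-1,3-dien-18,19-olide
Product: 18 12-acetoxy-7β-hydroxy-13,14,15,16-tetranor-neo-cleroda-1,3,8(17)-trien-18,19-olide
Conditions: Cp2TiCl2, Mn dust, THF, rt
Reagents that add atoms: none
Why: Titanocene-mediated homolytic epoxide opening (Nugent–RajanBabu) at tertiary C8, followed by β-hydrogen loss that is only possible from C17 because C9 is quaternary, should give the exocyclic allylic alcohol with the C7 configuration retained and both esters untouched.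

Step 17
Reactants: 18 12-acetoxy-7β-hydroxy-13,14,15,16-tetranor-neo-cleroda-1,3,8(17)-trien-18,19-olide
Product: 19 7β,12-dihydroxy-13,14,15,16-tetranor-neo-cleroda-1,3,8(17)-trien-18,19-olide
Conditions: K2CO3 (0.3 equiv), MeOH, 0 °C
Reagents that add atoms: none
Why: Base-catalysed transesterification removes the unhindered primary acetate quickly, while any methanolysis of the γ-lactone is reversed on neutral work-up.

Step 18
Reactants: 19 7β,12-dihydroxy-13,14,15,16-tetranor-neo-cleroda-1,3,8(17)-trien-18,19-olide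
Product: 20 7β-hydroxy-12-oxo-13,14,15,16-tetranor-neo-cleroda-1,3,8(17)-trien-18,19-olide (C12 aldehyde)
Conditions: TEMPO (cat.), PhI(OAc)2, CH2Cl2, rt
Reagents that add atoms: none
Why: The TEMPO/PhI(OAc)2 oxidation is selective for primary over hindered secondary alcohols, so C12 should become the aldehyde while the 7β-hydroxyl remains.

Step 19
Reactants: 20 7β-hydroxy-12-oxo-13,14,15,16-tetranor-neo-cleroda-1,3,8(17)-trien-18,19-olide
Product: 21 7β-acetoxy-12-oxo-13,14,15,16-tetranor-neo-cleroda-1,3,8(17)-trien-18,19-olide (C12 aldehyde)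
Conditions: Ac2O, pyridine, rt
Reagents that add atoms: acetic anhydride, CC(=O)OC(C)=O
Why: Acetylation of the equatorial 7β-hydroxyl installs the acetate of the target with retention at C7.

Step 20
Reactants: 21 7β-acetoxy-12-oxo-13,14,15,16-tetranor-neo-cleroda-1,3,8(17)-trien-18,19-olide; 22 3-bromofuran
Product: 25 7β-acetoxy-12-(tert-butyldimethylsilyloxy)-15,16-epoxy-neo-cleroda-1,3,8(17),13(16),14-pentaen-18,19-olide (both C12 epimers), via 3-furyllithium 23 (not isolated), via lithium alkoxide 24 (not isolated)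
Conditions: 22, n-BuLi, THF, −78 °C; add 21, −78 °C; then TBSOTf, −78 → −20 °C
Reagents that add atoms: tert-butyldimethylsilyl trifluoromethanesulfonate, CC(C)(C)[Si](C)(C)OS(=O)(=O)C(F)(F)F
Why: Bromine–lithium exchange gives 3-furyllithium, whose 1,2-addition to the aldehyde at −78 °C should outrun attack on the acetate and the lactone, and the alkoxide is silylated in the same flask.

Step 21
Reactants: 25 7β-acetoxy-12-(tert-butyldimethylsilyloxy)-15,16-epoxy-neo-cleroda-1,3,8(17),13(16),14-pentaen-18,19-olide
Product: 26 7β-acetoxy-12-(tert-butyldimethylsilyloxy)-15,16-epoxy-1β,16-cyclo-neo-cleroda-3,8(17),13(16),14-tetraen-18,19-olide (H1 α)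
Conditions: Me2AlCl (2.5 equiv), CH2Cl2, −78 → −40 °C; then DBU (cat.), rt
Reagents that add atoms: none
Why: Lewis-acid activation of the dienyl lactone should trigger an intramolecular vinylogous Friedel–Crafts alkylation (furan-terminated 1,6-conjugate addition) at C2 of the 3-alkylfuran, its most nucleophilic position, which forms the seven-membered ring C with the new C1 stereocentre fixed by the tether from the β-oriented C11, DBU then bringing the lactone alkene back into conjugation at C3=C4.

Step 22
Reactants: 26 7β-acetoxy-12-(tert-butyldimethylsilyloxy)-15,16-epoxy-1β,16-cyclo-neo-cleroda-3,8(17),13(16),14-tetraen-18,19-olide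
Product: 27 7β-acetoxy-12-hydroxy-15,16-epoxy-1β,16-cyclo-neo-cleroda-3,8(17),13(16),14-tetraen-18,19-olide
Conditions: HF·pyridine, THF, 0 °C → rt
Reagents that add atoms: none
Why: Fluoride cleavage of the secondary silyl ether frees the C12 carbinol without touching the acetate or the lactone.

Step 23
Reactants: 27 7β-acetoxy-12-hydroxy-15,16-epoxy-1β,16-cyclo-neo-cleroda-3,8(17),13(16),14-tetraen-18,19-olide
Product: 28 CNP0273675.1 (7β-acetoxy-12-oxo-15,16-epoxy-1β,16-cyclo-neo-cleroda-3,8(17),13(16),14-tetraen-18,19-olide)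
Conditions: Dess–Martin periodinane, NaHCO3, CH2Cl2, rt
Reagents that add atoms: none
Why: Dess–Martin oxidation converts the furyl carbinol into the C12 ketone under buffered neutral conditions, which removes the C12 stereocentre and completes the target.

Compound list
1 | andrographolide | C[C@@]12CC[C@H]([C@@]([C@H]1CCC(=C)[C@H]2C/C=C/3\[C@@H](COC3=O)O)(C)CO)O | starting material
2 | 19-O-(tert-butyldiphenylsilyl)andrographolide | C[C@@]12CC[C@H]([C@@]([C@H]1CCC(=C)[C@H]2C/C=C/3\[C@@H](COC3=O)O)(C)CO[Si](c4ccccc4)(c4ccccc4)C(C)(C)C)O | intermediate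
3 | 3α-hydroxy-19-(tert-butyldiphenylsilyloxy)-13,14,15,16-tetranor-ent-labd-8(17)-en-12-al | C[C@@]12CC[C@H]([C@@]([C@H]1CCC(=C)[C@H]2CC=O)(C)CO[Si](c3ccccc3)(c3ccccc3)C(C)(C)C)O | intermediate
4 | 19-(tert-butyldiphenylsilyloxy)-13,14,15,16-tetranor-ent-labd-8(17)-ene-3α,12-diol | C[C@@]12CC[C@H]([C@@]([C@H]1CCC(=C)[C@H]2CCO)(C)CO[Si](c3ccccc3)(c3ccccc3)C(C)(C)C)O | intermediate
5 | 12-acetoxy-19-(tert-butyldiphenylsilyloxy)-13,14,15,16-tetranor-ent-labd-8(17)-en-3α-ol | C[C@@]12CC[C@H]([C@@]([C@H]1CCC(=C)[C@H]2CCOC(C)=O)(C)CO[Si](c3ccccc3)(c3ccccc3)C(C)(C)C)O | intermediate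
6 | O-3 imidazol-1-ylcarbonothioate of 5 | C[C@@]12CC[C@H]([C@@]([C@H]1CCC(=C)[C@H]2CCOC(C)=O)(C)CO[Si](c3ccccc3)(c3ccccc3)C(C)(C)C)OC(=S)n3ccnc3 | intermediate
7 | 12-acetoxy-19-(tert-butyldiphenylsilyloxy)-13,14,15,16-tetranor-ent-labd-8(17)-ene | C[C@@]12CCC[C@@]([C@H]1CCC(=C)[C@H]2CCOC(C)=O)(C)CO[Si](c3ccccc3)(c3ccccc3)C(C)(C)C | intermediate
8 | 12-acetoxy-19-(tert-butyldiphenylsilyloxy)-13,14,15,16-tetranor-ent-labd-8(9)-ene | C[C@@]12CCC[C@@]([C@H]1CCC(C)=C2CCOC(C)=O)(C)CO[Si](c3ccccc3)(c3ccccc3)C(C)(C)C | intermediate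
9 | 12-acetoxy-19-(tert-butyldiphenylsilyloxy)-8β,9β-epoxy-13,14,15,16-tetranor-ent-labdane | C[C@]12CC[C@@H]3[C@](C)(CO[Si](c4ccccc4)(c4ccccc4)C(C)(C)C)CCC[C@@]3(C)[C@@]1(CCOC(C)=O)O2 | intermediate
10 | 12-acetoxy-19-(tert-butyldiphenylsilyloxy)-13,14,15,16-tetranor-neo-clerod-3-en-8β-ol | C[C@]1(O)CC[C@@]2(CO[Si](c3ccccc3)(c3ccccc3)C(C)(C)C)C(C)=CCC[C@@H]2[C@@]1(C)CCOC(C)=O | intermediate
11 | 12-acetoxy-13,14,15,16-tetranor-neo-clerod-3-ene-8β,19-diol | C[C@]1(O)CC[C@@]2(CO)C(C)=CCC[C@@H]2[C@@]1(C)CCOC(C)=O | intermediate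
12 | 12-acetoxy-13,14,15,16-tetranor-neo-clerod-3-ene-8β,18,19-triol | C[C@]1(O)CC[C@@]2(CO)C(CO)=CCC[C@@H]2[C@@]1(C)CCOC(C)=O | intermediate
13 | 12-acetoxy-8β-hydroxy-13,14,15,16-tetranor-neo-clerod-3-en-18,19-olide | C[C@]1(O)CC[C@@]23COC(=O)C2=CCC[C@@H]3[C@@]1(C)CCOC(C)=O | intermediate
14 | 2-bromo derivative of 13 (C2 epimers) | C[C@]1(O)CC[C@@]23COC(=O)C2=CC(Br)C[C@@H]3[C@@]1(C)CCOC(C)=O | intermediate (not isolated)
15 | 12-acetoxy-8β-hydroxy-13,14,15,16-tetranor-neo-cleroda-1,3-dien-18,19-olide | C[C@]1(O)CC[C@@]23COC(=O)C2=CC=C[C@@H]3[C@@]1(C)CCOC(C)=O | intermediate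
16 | 12-acetoxy-13,14,15,16-tetranor-neo-cleroda-1,3,7-trien-18,19-olide | CC1=CC[C@@]23COC(=O)C2=CC=C[C@@H]3[C@@]1(C)CCOC(C)=O | intermediate
17 | 12-acetoxy-7β,8β-epoxy-13,14,15,16-tetranor-neo-cleroda-1,3-dien-18,19-olide | C[C@@]12O[C@H]2C[C@@]34COC(=O)C3=CC=C[C@@H]4[C@@]1(C)CCOC(C)=O | intermediate
18 | 12-acetoxy-7β-hydroxy-13,14,15,16-tetranor-neo-cleroda-1,3,8(17)-trien-18,19-olide | C=C1[C@@H](O)C[C@@]23COC(=O)C2=CC=C[C@@H]3[C@@]1(C)CCOC(C)=O | intermediate
19 | 7β,12-dihydroxy-13,14,15,16-tetranor-neo-cleroda-1,3,8(17)-trien-18,19-olide | C=C1[C@@H](O)C[C@@]23COC(=O)C2=CC=C[C@@H]3[C@@]1(C)CCO | intermediate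
20 | 7β-hydroxy-12-oxo-13,14,15,16-tetranor-neo-cleroda-1,3,8(17)-trien-18,19-olide | C=C1[C@@H](O)C[C@@]23COC(=O)C2=CC=C[C@@H]3[C@@]1(C)CC=O | intermediate
21 | 7β-acetoxy-12-oxo-13,14,15,16-tetranor-neo-cleroda-1,3,8(17)-trien-18,19-olide | C=C1[C@@H](OC(C)=O)C[C@@]23COC(=O)C2=CC=C[C@@H]3[C@@]1(C)CC=O | intermediate
22 | 3-bromofuran | Brc1ccoc1 | starting material
23 | 3-furyllithium | [Li]c1ccoc1 | intermediate (not isolated)
24 | lithium C12 alkoxide of the 3-furyl carbinol (C12 epimers) | C=C1[C@@H](OC(C)=O)C[C@@]23COC(=O)C2=CC=C[C@@H]3[C@@]1(C)CC([O-])c1ccoc1.[Li+] | intermediate (not isolated)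
25 | 7β-acetoxy-12-(tert-butyldimethylsilyloxy)-15,16-epoxy-neo-cleroda-1,3,8(17),13(16),14-pentaen-18,19-olide (C12 epimers) | C=C1[C@@H](OC(C)=O)C[C@@]23COC(=O)C2=CC=C[C@@H]3[C@@]1(C)CC(O[Si](C)(C)C(C)(C)C)c1ccoc1 | intermediate
26 | 7β-acetoxy-12-(tert-butyldimethylsilyloxy)-15,16-epoxy-1β,16-cyclo-neo-cleroda-3,8(17),13(16),14-tetraen-18,19-olide (C12 epimers) | C=C1[C@@H](OC(C)=O)C[C@@]23COC(=O)C2=CC[C@H]2c4occc4C(O[Si](C)(C)C(C)(C)C)C[C@]1(C)[C@@H]23 | intermediate
27 | 7β-acetoxy-12-hydroxy-15,16-epoxy-1β,16-cyclo-neo-cleroda-3,8(17),13(16),14-tetraen-18,19-olide (C12 epimers) | C=C1[C@@H](OC(C)=O)C[C@@]23COC(=O)C2=CC[C@H]2c4occc4C(O)C[C@]1(C)[C@@H]23 | intermediate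
28 | CNP0273675.1 | C=C1[C@@H](OC(C)=O)C[C@@]23COC(=O)C2=CC[C@H]2c4occc4C(=O)C[C@]1(C)[C@@H]23 | target

Total step count: 23. Longest linear sequence: 23 steps (1 to 28); 3-bromofuran 22 enters in step 20.

Steps most likely to fail

1. Step 9. The epoxide may ionise at C8 and collapse by a semipinacol shift (ring contraction of ring B). The cascade may also stop by proton loss after the first or second shift, at the ent-halimane stage, or the C19 oxygen may capture the C10 cation. The fallback uses known steps, takes the cation chemistry in two isolated stages and replaces the weak CH2OSi migrating group by a formyl group.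
   - It sets out from 9. Exposure to BF3·OEt2 at 0 °C is asked only for the precedented first stage, epoxide opening with 1,2-methyl shift and proton loss, which should give the tetrasubstituted alkene 12-acetoxy-19-(tert-butyldiphenylsilyloxy)-13,14,15,16-tetranor-ent-halim-5(10)-en-8β-ol F1.
   - Buffered TBAF frees the primary alcohol 12-acetoxy-13,14,15,16-tetranor-ent-halim-5(10)-ene-8β,19-diol F2.
   - Dess–Martin oxidation gives the β,γ-unsaturated aldehyde 12-acetoxy-8β-hydroxy-13,14,15,16-tetranor-ent-halim-5(10)-en-19-al F3.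
   - Protonation of the alkene on its open β face at C10 (TfOH cat. or BF3·OEt2, CH2Cl2, −40 °C) generates the C5 cation. It is quenched by a 1,2-formyl shift on the α face, an acyl migration to an adjacent cation of the kind well established in epoxy-ketone and β,γ-unsaturated carbonyl rearrangements. Proton loss from C3 should then give 12-acetoxy-8β-hydroxy-13,14,15,16-tetranor-neo-clerod-3-en-19-al F4.
   - NaBH4 in MeOH at 0 °C reduces the aldehyde and the route is rejoined at 11.

2. Step 21. The 1,6-addition to the weakly electrophilic dienyl lactone may be slower than Lewis-acid ionisation of the furylcarbinyl silyl ether or of the allylic C7 acetate, or than decomposition of the furan. The fallback reverses the order of bond formation and needs no C12 protection.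
   - It sets out from 21. Pinnick oxidation (NaClO2, NaH2PO4, 2-methyl-2-butene) gives the acid 7β-acetoxy-13,14,15,16-tetranor-neo-cleroda-1,3,8(17)-trien-18,19-olid-12-oic acid F5.
   - Furan as cosolvent with BF3·OEt2 adds intermolecularly through its C2 to C1 (Friedel–Crafts 1,6-addition), from the β face because the α face is screened by the axial C20 and C19. After conjugation this gives 7β-acetoxy-1β-(furan-2-yl)-13,14,15,16-tetranor-neo-cleroda-3,8(17)-dien-18,19-olid-12-oic acid F6.
   - Intramolecular Friedel–Crafts acylation at furan C3 ((CF3CO)2O, CH2Cl2, high dilution) closes ring C and comes back to the route at 28.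

3. Step 2. The aldehyde may be over-oxidised to the acid, or permanganate may also attack the exocyclic C8=C17 alkene. The fallback sets out from 2. Nucleophilic (Weitz–Scheffer) epoxidation with t-BuOOH and DBU can only take the conjugated alkene and gives the 12,13-epoxide of 19-O-(tert-butyldiphenylsilyl)andrographolide F7. Periodic acid (H5IO6, THF/H2O) then cleaves the epoxide to the aldehyde, returning to the route at 3.

Further compounds
F1 | step 9 | 12-acetoxy-19-(tert-butyldiphenylsilyloxy)-13,14,15,16-tetranor-ent-halim-5(10)-en-8β-ol | C[C@]1(O)CCC2=C(CCC[C@@]2(C)CO[Si](c3ccccc3)(c3ccccc3)C(C)(C)C)[C@@]1(C)CCOC(C)=O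
F2 | step 9 | 12-acetoxy-13,14,15,16-tetranor-ent-halim-5(10)-ene-8β,19-diol | C[C@]1(O)CCC2=C(CCC[C@@]2(C)CO)[C@@]1(C)CCOC(C)=O
F3 | step 9 | 12-acetoxy-8β-hydroxy-13,14,15,16-tetranor-ent-halim-5(10)-en-19-al | C[C@]1(O)CCC2=C(CCC[C@@]2(C)C=O)[C@@]1(C)CCOC(C)=O
F4 | step 9 | 12-acetoxy-8β-hydroxy-13,14,15,16-tetranor-neo-clerod-3-en-19-al | C[C@]1(O)CC[C@@]2(C=O)C(C)=CCC[C@@H]2[C@@]1(C)CCOC(C)=O
F5 | step 21 | 7β-acetoxy-13,14,15,16-tetranor-neo-cleroda-1,3,8(17)-trien-18,19-olid-12-oic acid | C=C1[C@@H](OC(C)=O)C[C@@]23COC(=O)C2=CC=C[C@@H]3[C@@]1(C)CC(=O)O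
F6 | step 21 | 7β-acetoxy-1β-(furan-2-yl)-13,14,15,16-tetranor-neo-cleroda-3,8(17)-dien-18,19-olid-12-oic acid | C=C1[C@@H](OC(C)=O)C[C@@]23COC(=O)C2=CC[C@@H](c4ccco4)[C@@H]3[C@@]1(C)CC(=O)O
F7 | step 2 | 12,13-epoxide of 19-O-(tert-butyldiphenylsilyl)andrographolide (epoxide epimers) | C[C@@]12CC[C@H]([C@@]([C@H]1CCC(=C)[C@H]2CC3OC34[C@@H](COC4=O)O)(C)CO[Si](c5ccccc5)(c5ccccc5)C(C)(C)C)O
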